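Wednesday's flask, with everything in at the start, is the neighbour against which we hold the dosed flasks.

all flasks: base 0.0200 equiv; time 8.0 min

| run | substrate | coupling partner | remark |
|---|---|---|---|
| Friday's | 0.10 M (fed, over 1.5 min) | 0.900 equiv | all else is in the flask from the start; the feed brings no volume worth counting |
| Tuesday's | 0.10 M (in portions, 3, over 6.0 min) | 0.900 equiv | first portion at the start, last at 6.0 min |
| Sunday's | 0.10 M (fed, over 6.0 min) | 0.900 equiv | all else is in the flask from the start; the feed brings no volume worth counting |
| Monday's | 0.10 M | 0.900 equiv (fed, over 6.0 min) | all else is in the flask from the start; the feed brings no volume worth counting |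
| Wednesday's | 0.10 M | 0.900 equiv | everything together at the start |

    substrate + target ⇌ idle adduct, settled at all times (K1 = 133 L mol⁻¹)
    base + by-product ⇌ salt, settled at all times (K2 = 6.25 × 10⁵ L mol⁻¹)
    substrate + coupling partner + by-product → target + 2 by-product (k3 = 71.3 L² mol⁻² min⁻¹)
    target ⇌ isomer of the product (K4 = 12.4, k4 = 0.733 min⁻¹)
    substrate + coupling partner → target + by-product (k5 = 0.188 L mol⁻¹ min⁻¹)

- a species is counted by the substrate in it: one idle adduct counts as two
- amounts and yields of target count idle adduct too
- in an amount of target, one idle adduct counts as one target
- run time (Friday's): 8.0 min

* the flask that comes out highest in amount of target, in percent of the substrate charged, or "all alike" when all lie within 1.5 percentage points (Friday's / Tuesday's / Sunday's / Monday's / Wednesday's / all alike)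
* target at the end, in percent of the substrate charged, Friday's
* target at the end, in percent of the substrate charged, Tuesday's
* target at the end, in percent of the substrate charged, Sunday's
* target at the end, in percent of the substrate charged, Monday's
* target at the end, in percent of the substrate charged, Wednesday's

The bench rule is to read a slow step off its half-life. The coupling without by-product gives substrate a half-life of 41 min at Wednesday's charge, so in 8.0 min the rule promises about 12.7 % conversion.

The border is a ratio of constants. The coupling with by-product equals the plain one at a free by-product of 0.00264 M. While base and salt stand equal, free by-product sits at 1.60 × 10⁻⁶ M, far less than that. So the rule holds until the plain coupling has filled the base, and we freeze substrate and coupling partner at their charges, since the base charge is far smaller than either. That gives the dead time, the time for the plain coupling to make as much by-product as there is base (the induction period):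

t_dead = c_base / (k · c_substrate · c_partner) = 0.00200 M / (0.188 L mol⁻¹ min⁻¹ × 0.10 M × 0.0900 M) = 1.18 min

Past it, by-product doubles in about 1.08 min at Wednesday's charge, which is shorter than the run, so the rule fails there, and the dead time is the figure we hold between the flasks.

Dosing stretches it. In Sunday's and Monday's the plain rate ramps up, so by-product grows with the square of time:

t_dead = sqrt(2 · t_dead,Wednesday · t_feed) = 3.77 min

Friday's feed ends sooner than the same formula's 1.88 min, so the plain rate stands at its full value from then on, which gives 1.93 min. Tuesday's first portion holds a third of the substrate, which gives 3.55 min, though the second portion arrives earlier, at 3.00 min. We commit to Wednesday's first, Friday's next and the slow-dosed flasks well behind.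

The forecast names Wednesday's, with target at Friday's 29 %, Tuesday's 18.5 %, Sunday's 17.5 %, Monday's 18 % and Wednesday's 32 %. Its ground is that by-product “is held back by the base until about 0.002 M has formed”.

The simulation gives Wednesday's highest, as forecast: Friday's 26.3 %, Tuesday's 14.5 %, Sunday's 15.0 %, Monday's 15.2 %, Wednesday's 28.7 %.

Wednesday's base falls under 2 % of its charge at 1.24 min, beside the dead time of 1.18 min. The same division serves a neighbour of Tuesday's charged with 0.00500 equiv of base. Its first portion gives 0.887 min, which is shorter than the 3.00 min before the second portion and shorter than Tuesday's 3.55 min. That neighbour ends at 19.5 % of target, against Tuesday's 14.5 %.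

The rate constants are invented; no experiment stands behind them.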